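The data are simulated from invented constants.

We cannot read an early excess from the runs so far. The first larch reading shows 2.2% and 0% of the two products, with a scatter of 1 percentage point on each. We therefore carry a rate, not an excess.

| flask | left-handed substrate | right-handed substrate | partner | precatalyst | remark | time |
|---|---|---|---|---|---|---|
| birch | 8.5 mM | 8.5 mM | 13.6 mM (fed, over 30 min) | 1.7 mM | run made earlier |  |
| alder | 34 mM | 34 mM | 13.6 mM (fed, over 30 min) | 1.7 mM | run made earlier |  |
| larch | 17 mM | 17 mM | 20 mM (fed, over 30 min) | 1.7 mM | run made earlier |  |
| flask | 17 mM | 17 mM | 13.6 mM (fed, over 30 min) | 1.7 mM |  | 25 h |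

- birch (time / h: left-handed product / %, right-handed product / %): 2.50: 1.5, 0.2; 5.00: 2.2, 0; 8.00: 5.0, 0.6; 10.0: 5.4, 0.8; 12.0: 9.2, 1.5; 15.0: 10.1, 1.4
- alder (time / h: left-handed product / %, right-handed product / %): 1.33: 0, 0.1; 2.00: 1.6, 1.8; 3.00: 0, 0; 5.00: 1.1, 0.1; 10.0: 3.3, 0; 15.0: 3.0, 1.6
- larch (time / h: left-handed product / %, right-handed product / %): 3.00: 2.2, 0; 6.00: 3.1, 1.5; 10.0: 7.8, 3.6; 12.0: 9.1, 1.4; 15.0: 11.3, 2.3

(readings scatter by 1 percentage point)

- free catalyst is single-handed; left-handed substrate and right-handed substrate are mirror images of each other, charged as a racemate, each of them at the stated concentration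
- an excess is the difference of the two amounts in percent of their sum
- an excess is below zero if the other one leads

- excess of left-handed product over right-handed product in the product at 30 min
- excess of left-handed product over right-handed product in the product at 25 h
- part of the left-handed substrate and right-handed substrate charged together that has reacted at 25 h

We order the times from short to long. The feed of partner takes 30 min, far shorter than the 25 h asked about, so we treat partner as present from the start. Next come the readings, which end at 15.0 h. Over that span the summed products of the larch run grow roughly in step with time, within the scatter, so we freeze the rate. The larch run and this flask share a substrate charge of 17 mM, and they differ in partner. From the last larch reading we take 0.0154 h⁻¹, the partner burn rate: product formed per hour per unit of partner charged, at this substrate charge. It is a pseudo-first-order constant in partner. Its inverse, 64.9 h, is the longest time on our ladder, but it is only 2.60 times the asked time. If one partner goes per product, our reckoning spends 38.5% of the partner charge by 25 h, so holding partner at its charge is a crude freeze, and we take it for a first figure. For this flask, with 13.6 mM of partner so frozen, our reckoning gives 15.4% reacted at 25 h.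

The forecast gave 68%, 64% and 12.5%, the last below our figure, and said of the first: “The 30-min value is an extrapolation, so it is uncertain.”

The flask gives an excess of 81.7% at 30 min and 66.9% at 25 h, with 16.7% reacted.

    free catalyst + left-handed substrate ⇌ catalyst intermediate A (K = 47.0 M⁻¹, k = 2800 M⁻¹ h⁻¹)
    free catalyst + right-handed substrate ⇌ catalyst intermediate B (K = 93.0 M⁻¹, k = 500 M⁻¹ h⁻¹)
    partner + catalyst intermediate A → free catalyst + left-handed product (k = 62.0 M⁻¹ h⁻¹)
    partner + catalyst intermediate B → free catalyst + right-handed product (k = 6.20 M⁻¹ h⁻¹)
    left-handed substrate ⇌ right-handed substrate (k = 0.290 h⁻¹)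
    partner + precatalyst → free catalyst + spent reagent (k = 13.0 M⁻¹ h⁻¹)
    2 free catalyst → spent catalyst (k = 29.0 M⁻¹ h⁻¹)

The burn rate 0.0154 h⁻¹ gave 15.4% for this flask, against 16.7%. For the neighbour flask with 54 mM of partner it gives 61.1%, and that neighbour reached 60.6%. In this flask the reacted part stands where it does because of two things together: the return of catalyst intermediate A to free catalyst and left-handed substrate, and the hour of the reading. Without that return, this flask reaches 34.3% at 25 h; with it, read at 250 h, this flask reaches 34.1%.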